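## Retrosynthetic overview

1. Core numbering: C1H2–O2–C3H(Ar1, guaiacyl)–C3a–C4H2–O5–C6H(Ar2, prenyloxyaryl)–C6a. Ring A holds O2 and ring B holds O5. The SMILES reads 3R,3aS,6R,6aS with both aryl groups exo, so the target is the monoprenyl ether of (−)-pinoresinol.
2. Enabling feature: C4 is an isolated CH2 between O5 and C3a (a formaldehyde carbon), and C3a–C3 is a masked styrene whose C3 is benzylic and carries O2. The O2–C1 arm and the O5–C6 arm both hang on C6a, so one CH2O can first bridge O5 and a C1 carboxyl group in a temporary six-membered ring.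
3. Key disconnection: C3a–C4 together with C3–O2. The C1-oxo bicycle (furofuranone) is an isomer of a cis-5-styryl-6-aryl-1,3-dioxan-4-one, and a Lewis acid opens the temporary ring and closes rings B and A in one event (Prins carbolactonisation).
4. The dioxanone comes from CH2O and a syn β-hydroxy acid. That acid is made by an Evans aldol reaction (C6–C6a bond, two stereocentres) of a styrylacetyl imide with a vanillin sulfonate, and both aryl units come from vanillin.
5. After the key step, C1=O is taken to CH2 (lactol, then silane), the mesylate on Ar2 is exchanged for the prenyl ether, and the tosylate on Ar1 is cleaved to the free phenol. Ring order: temporary dioxanone first, then rings B and A together.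

Key step: step 8

## Route

Step 1
Reactants: 1 vanillin (4-hydroxy-3-methoxybenzaldehyde)
Product: 2 4-formyl-2-methoxyphenyl 4-methylbenzenesulfonate
Conditions: TsCl (1.1 equiv), Et3N, CH2Cl2, 0 °C to rt
Reagents that add atoms: 4-methylbenzenesulfonyl chloride, Cc1ccc(cc1)S(=O)(=O)Cl
Why: O-sulfonylation of the phenol turns the para oxygen of the future Ar1 into an electron-poor substituent that is stable to base and Lewis acid and has no acidic α-hydrogen; no stereocenter is formed.

Step 2
Reactants: 2 4-formyl-2-methoxyphenyl 4-methylbenzenesulfonate; 3 (2-carboxyethyl)triphenylphosphonium bromide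
Product: 5 (E)-4-[3-methoxy-4-(tosyloxy)phenyl]but-3-enoic acid, via ylide carboxylate 4 (not isolated)
Conditions: 3, NaN(SiMe3)2 (2.1 equiv), THF, 0 °C; then 2, 0 °C to rt; aq. HCl; crystallisation
Reagents that add atoms: none
Why: Wittig olefination with the carboxylate-bearing ylide should give mainly the (E)-β,γ-unsaturated acid with aromatic aldehydes, and crystallisation should remove any (Z)-isomer.

Step 3
Reactants: 5 (E)-4-[3-methoxy-4-(tosyloxy)phenyl]but-3-enoic acid; 6 (R)-4-benzyl-1,3-oxazolidin-2-one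
Product: 8 (R)-4-benzyl-3-{(E)-4-[3-methoxy-4-(tosyloxy)phenyl]but-3-enoyl}-1,3-oxazolidin-2-one, via mixed pivalic anhydride 7 (not isolated)
Conditions: Me3CCOCl, Et3N, THF, −20 °C; then LiCl, 6, −20 °C to rt
Reagents that add atoms: none
Why: N-acylation of the Evans auxiliary through the mixed anhydride under LiCl/Et3N conditions avoids strong base, so the styrene-conjugated β,γ-alkene should neither migrate nor isomerise.

Step 4
Reactants: 1 vanillin
Product: 9 4-formyl-2-methoxyphenyl methanesulfonate
Conditions: MsCl (1.1 equiv), Et3N, CH2Cl2, 0 °C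
Reagents that add atoms: methanesulfonyl chloride, CS(=O)(=O)Cl
Why: O-mesylation gives Ar2 an electron-withdrawing mask that can later be removed in the presence of the tosylate; no stereocenter is formed.

Step 5
Reactants: 8 (R)-4-benzyl-3-{(E)-4-[3-methoxy-4-(tosyloxy)phenyl]but-3-enoyl}-1,3-oxazolidin-2-one; 9 4-formyl-2-methoxyphenyl methanesulfonate
Product: 12 (4R)-4-benzyl-3-[(2R,3E)-2-{(R)-hydroxy[3-methoxy-4-(mesyloxy)phenyl]methyl}-4-[3-methoxy-4-(tosyloxy)phenyl]but-3-enoyl]-1,3-oxazolidin-2-one, via dibutylboron dienolate 10 (not isolated), via dibutylboron aldolate 11 (not isolated)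
Conditions: Bu2BOTf (1.1 equiv), Et3N (1.3 equiv), CH2Cl2, −78 to 0 °C; then 9, −78 to 0 °C; pH 7 buffer, MeOH, 30% H2O2, 0 °C
Reagents that add atoms: none
Why: In this Evans syn aldol reaction the (Z)-boron dienolate reacts at its α-carbon through a Zimmerman–Traxler chair on the face away from the benzyl group of the (R)-auxiliary, which should set C6a and C6 (2R and carbinol R) and leave the (E)-styryl group untouched.

Step 6
Reactants: 12 syn-aldol imide
Product: 14 (2R,3E)-2-{(R)-hydroxy[3-methoxy-4-(mesyloxy)phenyl]methyl}-4-[3-methoxy-4-(tosyloxy)phenyl]but-3-enoic acid, via lithium peroxycarboxylate 13 (not isolated)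
Conditions: LiOH (2 equiv), 30% H2O2, THF/H2O, 0 °C; then aq. Na2SO3; aq. HCl to pH 3
Reagents that add atoms: hydrogen peroxide, OO
Why: Hydroperoxide cleavage of the N-acyl oxazolidinone at the exocyclic carbonyl (standard auxiliary removal) at 0 °C should spare the C6a–H, the aryl sulfonates and both stereocentres, and the auxiliary is recovered.

Step 7
Reactants: 14 syn β-hydroxy acid
Product: 15 (5R,6R)-6-[3-methoxy-4-(mesyloxy)phenyl]-5-{(E)-2-[3-methoxy-4-(tosyloxy)phenyl]ethenyl}-1,3-dioxan-4-one (substituents cis)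
Conditions: (CH2O)n (5 equiv), TsOH·H2O (5 mol %), benzene, reflux, Dean–Stark trap
Reagents that add atoms: formaldehyde (from paraformaldehyde), C=O
Why: Acid-catalysed acetalisation of a β-hydroxy acid with formaldehyde gives the 1,3-dioxan-4-one; the two stereocentres are spectators that end cis on the ring, and the electron-poor aryl groups suppress benzylic ionisation and styrene protonation.

Step 8
Reactants: 15 cis-5-styryl-6-aryl-1,3-dioxan-4-one
Product: 17 (3R,3aS,6R,6aR)-6-[3-methoxy-4-(mesyloxy)phenyl]-3-[3-methoxy-4-(tosyloxy)phenyl]tetrahydro-1H,3H-furo[3,4-c]furan-1-one (cis-fused; both aryl groups exo), via oxocarbenium silyl ester triflate 16 (not isolated)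
Conditions: Me3SiOTf (0.3 equiv), 2,6-di-tert-butyl-4-methylpyridine (0.1 equiv), CH2Cl2 (0.02 M), −78 to 0 °C; Et3N quench
Reagents that add atoms: none
Why: Proposed new method: Me3SiOTf silylates the carbonyl oxygen of the cyclic acyloxy acetal 15, the CH2–O(acyl) bond ionises to oxocarbenium silyl ester 16, the styrene carbon C3a attacks the CH2=O+ carbon C4 while the ester carbonyl oxygen adds to C3 on the opposite alkene face, and loss of Me3Si+ returns the catalyst, so that the step is a pure isomerisation. The closest known reaction types are the oxonium-Prins cyclisation of styrenyl homoallylic acetals and α-acyloxy ethers to 2,3-disubstituted tetrahydrofurans, the Lewis-acid substitution of 1,3-dioxan-4-ones at the acetal carbon with carboxylate as leaving group, and the 5-endo halolactonisation of (E)-4-arylbut-3-enoic acids, of which this is the carbon-electrophile counterpart. Ring B closes through the C3a–C4 bond, 5-exo-trig at the alkene and endo at the oxocarbenium ion, and ring A closes as a γ-lactone through the C3–O2 bond, 5-endo-trig at the alkene. C3a is controlled by C6a, because the electrophilic arm (C6–O5=CH2) and the nucleophilic arm (C1 carboxyl) both hang on C6a and must straddle the alkene, which can only give the cis-fused bicycle, and C3 is controlled by the (E)-geometry, because anti addition puts Ar1 trans to C4, that is exo. The step needs ionisation toward O5 only, attack through C3a instead of 6-endo attack or 2-oxonia-Cope rearrangement through C3, and benzylic C–O bonds that do not ionise: the first is secured by the carboxyl oxidation level of C1 (carboxylate leaves, alkoxide does not), the second by the aryl group on C3 and the carboxyl group on C6a, the third by the two sulfonyloxy groups that make both rings electron-poor. Return of the carboxylate oxygen to C4 only regenerates 15, so capture at oxygen is degenerate and costs nothing.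

Step 9
Reactants: 17 furofuranone
Product: 18 (3R,3aS,6R,6aR)-6-[3-methoxy-4-(mesyloxy)phenyl]-3-[3-methoxy-4-(tosyloxy)phenyl]tetrahydro-1H,3H-furo[3,4-c]furan-1-ol (mixture of C1 anomers)
Conditions: iBu2AlH (1.2 equiv), CH2Cl2, −78 °C; aq. potassium sodium tartrate
Reagents that add atoms: none
Why: Partial reduction of the γ-lactone stops at the aluminium lactolate at low temperature, aryl sulfonates are inert, and the only new centre (C1) is removed again in step 10.

Step 10
Reactants: 18 lactol
Product: 19 (3R,3aS,6R,6aS)-6-[3-methoxy-4-(mesyloxy)phenyl]-3-[3-methoxy-4-(tosyloxy)phenyl]tetrahydro-1H,3H-furo[3,4-c]furan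
Conditions: Et3SiH (3 equiv), BF3·OEt2 (2 equiv), CH2Cl2, −78 to −20 °C
Reagents that add atoms: none
Why: Ionic silane reduction of the lactol through the C1 oxocarbenium ion is the standard lactol-to-cyclic-ether deoxygenation, and the electron-poor aryl groups should keep the C3–O2 and C6–O5 bonds from ionising, so no stereocenter is touched.

Step 11
Reactants: 19 furofuran mesylate tosylate
Product: 20 (3R,3aS,6R,6aS)-6-(4-hydroxy-3-methoxyphenyl)-3-[3-methoxy-4-(tosyloxy)phenyl]tetrahydro-1H,3H-furo[3,4-c]furan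
Conditions: LiN(iPr)2 (2.5 equiv), THF, −78 to 0 °C; aq. NH4Cl
Reagents that add atoms: none
Why: The aryl mesylate is cleaved by α-deprotonation and loss of sulfene (E1cB), a path closed to the tosylate because it has no hydrogen on the sulfur-bound carbon, so only the Ar2 phenol should be released.

Step 12
Reactants: 20 Ar2 phenol Ar1 tosylate
Product: 21 (3R,3aS,6R,6aS)-6-{3-methoxy-4-[(3-methylbut-2-en-1-yl)oxy]phenyl}-3-[3-methoxy-4-(tosyloxy)phenyl]tetrahydro-1H,3H-furo[3,4-c]furan
Conditions: prenyl bromide (1.2 equiv), K2CO3, acetone, 45 °C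
Reagents that add atoms: 1-bromo-3-methylbut-2-ene, CC(C)=CCBr
Why: In this Williamson ether synthesis the phenoxide attacks the primary carbon of prenyl bromide (SN2), while the tosylate keeps the Ar1 oxygen blocked.

Step 13
Reactants: 21 prenyl ether tosylate
Product: 22 target, 4-[(3R,3aS,6R,6aS)-6-{3-methoxy-4-[(3-methylbut-2-en-1-yl)oxy]phenyl}tetrahydro-1H,3H-furo[3,4-c]furan-3-yl]-2-methoxyphenol
Conditions: Mg turnings (10 equiv), MeOH, rt, sonication; aq. NH4Cl
Reagents that add atoms: none
Why: Reductive S–O cleavage of the aryl tosylate by electron transfer from Mg in MeOH at room temperature should leave the isolated trisubstituted alkene, the aryl prenyl ether and the benzylic ethers untouched, so no stereocenter is at risk.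

## Compound list

1 | vanillin | COc1cc(C=O)ccc1O | starting material
2 | 4-formyl-2-methoxyphenyl 4-methylbenzenesulfonate | COc1cc(C=O)ccc1OS(=O)(=O)c1ccc(C)cc1 | intermediate
3 | (2-carboxyethyl)triphenylphosphonium bromide | OC(=O)CC[P+](c1ccccc1)(c1ccccc1)c1ccccc1.[Br-] | starting material
4 | sodium 3-(triphenylphosphoranylidene)propanoate (ylide carboxylate) | [Na+].[O-]C(=O)C[CH-][P+](c1ccccc1)(c1ccccc1)c1ccccc1 | intermediate
5 | (E)-4-[3-methoxy-4-(tosyloxy)phenyl]but-3-enoic acid | OC(=O)C/C=C/c1ccc(OS(=O)(=O)c2ccc(C)cc2)c(OC)c1 | intermediate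
6 | (R)-4-benzyl-1,3-oxazolidin-2-one | O=C1N[C@H](Cc2ccccc2)CO1 | starting material
7 | mixed pivalic anhydride of 5 | CC(C)(C)C(=O)OC(=O)C/C=C/c1ccc(OS(=O)(=O)c2ccc(C)cc2)c(OC)c1 | intermediate
8 | (R)-4-benzyl-3-{(E)-4-[3-methoxy-4-(tosyloxy)phenyl]but-3-enoyl}-1,3-oxazolidin-2-one | O=C(C/C=C/c1ccc(OS(=O)(=O)c2ccc(C)cc2)c(OC)c1)N1[C@H](Cc2ccccc2)COC1=O | intermediate
9 | 4-formyl-2-methoxyphenyl methanesulfonate | COc1cc(C=O)ccc1OS(C)(=O)=O | intermediate
10 | (Z)-dibutylboron dienolate of 8 | CCCCB(CCCC)O/C(=C\C=C\c1ccc(OS(=O)(=O)c2ccc(C)cc2)c(OC)c1)N1[C@H](Cc2ccccc2)COC1=O | intermediate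
11 | dibutylboron aldolate of 12 | O=C(N1[C@H](Cc2ccccc2)COC1=O)[C@H](/C=C/c1ccc(OS(=O)(=O)c2ccc(C)cc2)c(OC)c1)[C@@H](OB(CCCC)CCCC)c1ccc(OS(C)(=O)=O)c(OC)c1 | intermediate
12 | syn-aldol imide (2R, carbinol R, 3E, auxiliary 4R) | O=C(N1[C@H](Cc2ccccc2)COC1=O)[C@H](/C=C/c1ccc(OS(=O)(=O)c2ccc(C)cc2)c(OC)c1)[C@@H](O)c1ccc(OS(C)(=O)=O)c(OC)c1 | intermediate
13 | lithium peroxycarboxylate of 14 | [Li+].[O-]OC(=O)[C@H](/C=C/c1ccc(OS(=O)(=O)c2ccc(C)cc2)c(OC)c1)[C@@H](O)c1ccc(OS(C)(=O)=O)c(OC)c1 | intermediate
14 | syn β-hydroxy acid (2R, carbinol R, 3E) | OC(=O)[C@H](/C=C/c1ccc(OS(=O)(=O)c2ccc(C)cc2)c(OC)c1)[C@@H](O)c1ccc(OS(C)(=O)=O)c(OC)c1 | intermediate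
15 | (5R,6R)-cis-5-styryl-6-aryl-1,3-dioxan-4-one | O=C1OCO[C@@H](c2ccc(OS(C)(=O)=O)c(OC)c2)[C@H]1/C=C/c1ccc(OS(=O)(=O)c2ccc(C)cc2)c(OC)c1 | intermediate
16 | ring-opened oxocarbenium trimethylsilyl ester triflate | C=[O+][C@@H](c1ccc(OS(C)(=O)=O)c(OC)c1)[C@@H](/C=C/c1ccc(OS(=O)(=O)c2ccc(C)cc2)c(OC)c1)C(=O)O[Si](C)(C)C.[O-]S(=O)(=O)C(F)(F)F | intermediate
17 | (3R,3aS,6R,6aR)-furofuranone, both aryl groups exo | COc1cc([C@@H]2OC(=O)[C@@H]3[C@H]2CO[C@H]3c2ccc(OS(C)(=O)=O)c(OC)c2)ccc1OS(=O)(=O)c1ccc(C)cc1 | intermediate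
18 | lactol (C1 anomers) | COc1cc([C@@H]2OC(O)[C@@H]3[C@H]2CO[C@H]3c2ccc(OS(C)(=O)=O)c(OC)c2)ccc1OS(=O)(=O)c1ccc(C)cc1 | intermediate
19 | (3R,3aS,6R,6aS)-furofuran, Ar2 mesylate, Ar1 tosylate | COc1cc([C@@H]2OC[C@@H]3[C@H]2CO[C@H]3c2ccc(OS(C)(=O)=O)c(OC)c2)ccc1OS(=O)(=O)c1ccc(C)cc1 | intermediate
20 | furofuran, Ar2 free phenol, Ar1 tosylate | COc1cc([C@@H]2OC[C@@H]3[C@H]2CO[C@H]3c2ccc(O)c(OC)c2)ccc1OS(=O)(=O)c1ccc(C)cc1 | intermediate
21 | furofuran, Ar2 prenyl ether, Ar1 tosylate | COc1cc([C@@H]2OC[C@@H]3[C@H]2CO[C@H]3c2ccc(OCC=C(C)C)c(OC)c2)ccc1OS(=O)(=O)c1ccc(C)cc1 | intermediate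
22 | CNP0185952.2, (−)-pinoresinol monoprenyl ether | COc1cc([C@@H]2OC[C@@H]3[C@H]2CO[C@H]3c2ccc(OCC=C(C)C)c(OC)c2)ccc1O | target

## Step count and risks

Total step count: 13. Longest linear sequence: 12 steps (1, 2, 3, then 5 to 13).

**Step 8.** The formaldehyde acyloxy acetal may fail to ionise. The oxocarbenium ion may drain through 2-oxonia-Cope rearrangement, or an unassisted cyclisation may take the wrong alkene face and end in elimination.
- The fallback runs the same C3a–C4 closure at the alcohol oxidation level by known acetal-initiated oxonium-Prins chemistry. It sets out from 12.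
- MOMCl and iPr2NEt (CH2Cl2, reflux) give the methoxymethyl ether imide F1.
- LiBH4 (THF, one equivalent of H2O, 0 °C) removes the auxiliary to give the primary alcohol F2.
- TBSCl and imidazole give the silyl ether F3.
- Catalytic Me3SiOTf (CH2Cl2, −78 °C) ionises the MOM ether. The styrene closes ring B and the bulky silyl ether oxygen closes ring A.
- The fallback comes back to the route at 19, so steps 9 and 10 fall away.

**Step 7.** Heating with acid may dehydrate the β-hydroxy acid or build open-chain formals instead of the six-membered ring.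
- The fallback replaces dehydrative acetalisation by aprotic silyl-transfer acetalisation (Noyori type). It sets out from 14.
- Me3SiCl and Et3N give the bis(trimethylsilyl) derivative F4.
- F4 is treated with 1,3,5-trioxane and catalytic Me3SiOTf in CH2Cl2 at −78 °C.
- The fallback comes back to the route at 15.

**Step 11.** The base may cleave the mesylate incompletely, or it may also attack the tosylate or its benzylic methyl group, so that the two phenols lose their differentiation.
- The fallback gives up differentiation and uses the symmetry of the core. It sets out from 19.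
- KOH in dioxane/H2O at 60 °C removes both sulfonates to give (−)-pinoresinol F5.
- The two phenols of F5 are homotopic about the C2 axis.
- Alkylation with one equivalent of prenyl bromide (K2CO3, acetone) run to partial conversion, with unreacted F5 recycled, can therefore give only one monoether.
- The fallback comes back to the route at 22.

Further compounds
F1 | step 8 | (4R)-4-benzyl-3-[(2R,3E)-2-{(R)-(methoxymethoxy)[3-methoxy-4-(mesyloxy)phenyl]methyl}-4-[3-methoxy-4-(tosyloxy)phenyl]but-3-enoyl]-1,3-oxazolidin-2-one | O=C(N1[C@H](Cc2ccccc2)COC1=O)[C@H](/C=C/c1ccc(OS(=O)(=O)c2ccc(C)cc2)c(OC)c1)[C@@H](OCOC)c1ccc(OS(C)(=O)=O)c(OC)c1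
F2 | step 8 | (2S,3E)-2-{(R)-(methoxymethoxy)[3-methoxy-4-(mesyloxy)phenyl]methyl}-4-[3-methoxy-4-(tosyloxy)phenyl]but-3-en-1-ol | OC[C@H](/C=C/c1ccc(OS(=O)(=O)c2ccc(C)cc2)c(OC)c1)[C@@H](OCOC)c1ccc(OS(C)(=O)=O)c(OC)c1
F3 | step 8 | tert-butyldimethylsilyl ether of F2 | CC(C)(C)[Si](C)(C)OC[C@H](/C=C/c1ccc(OS(=O)(=O)c2ccc(C)cc2)c(OC)c1)[C@@H](OCOC)c1ccc(OS(C)(=O)=O)c(OC)c1
F4 | step 7 | trimethylsilyl ester trimethylsilyl ether of 14 | C[Si](C)(C)OC(=O)[C@H](/C=C/c1ccc(OS(=O)(=O)c2ccc(C)cc2)c(OC)c1)[C@@H](O[Si](C)(C)C)c1ccc(OS(C)(=O)=O)c(OC)c1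
F5 | step 11 | (−)-pinoresinol | COc1cc([C@@H]2OC[C@@H]3[C@H]2CO[C@H]3c2ccc(O)c(OC)c2)ccc1O
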